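The route rests on disconnecting the two allylic C–O bonds at C2 and C5 of the cyclohexene ring to dioxygen and a C2=C3–C4=C5 diene. The feature exploited is the C2(O)–C3=C4–C5(O) ene-1,4-dioxygen unit of the carbocycle. One singlet-oxygen [4+2] cycloaddition forms both C–O bonds, leaves the C3=C4 alkene and closes a 2,3-dioxabicyclo[2.2.2]octene on the face of the C1 hydroxyl. The precursor is a cyclohexa-2,4-dienol whose C1 (tertiary OH, C7 benzoate) comes from microbial dihydroxylation of benzoate and whose C6 oxygen is inverted to a trans silyl ether that blocks the other face. Base-induced peroxide opening, then ketone reduction, inverts C5 alone.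

Key step: step 7

Remark: ring atoms keep one numbering in all compounds (C1 quaternary carbinol, C2–C5, C6 the carbinol carbon next to C1, C7 the exocyclic CH2). The dehydrogenase-deficient strain Ralstonia eutropha B9 is assumed to be an accessible biocatalyst.

Step 1
Reactants: 1 sodium benzoate; 2 dioxygen
Product: 3 (1S,6R)-1,6-dihydroxycyclohexa-2,4-diene-1-carboxylic acid (cis diol)
Conditions: Ralstonia eutropha B9 whole cells (benzoate 1,2-dioxygenase, no diol dehydrogenase), fructose mineral medium, air, 30 °C; then HCl to pH 3, EtOAc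
Reagents that add atoms: dioxygen, O=O
Why: Enzymatic dearomatising cis-dihydroxylation (arene dioxygenase) delivers both atoms of one O2 to the ipso and ortho carbons from the same face, which fixes C1 in the configuration the target needs and places the C6 hydroxyl cis to it, and the blocked mutant cannot rearomatise the diol.

Step 2
Reactants: 3 (1S,6R)-1,6-dihydroxycyclohexa-2,4-diene-1-carboxylic acid; 4 iodomethane
Product: 5 methyl (1S,6R)-1,6-dihydroxycyclohexa-2,4-diene-1-carboxylate
Conditions: MeI, KHCO3, DMF, 20 °C
Reagents that add atoms: iodomethane, CI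
Why: SN2 O-alkylation of the carboxylate under weakly basic conditions should form the ester without exposing the acid-labile dienediol to acid, and bicarbonate is too weak to alkylate either hydroxyl.

Step 3
Reactants: 5 methyl (1S,6R)-1,6-dihydroxycyclohexa-2,4-diene-1-carboxylate
Product: 6 (1R,6R)-1-(hydroxymethyl)cyclohexa-2,4-diene-1,6-diol (cis C1/C6 hydroxyls)
Conditions: LiAlH4, THF, 0 °C; aqueous NaOH work-up
Reagents that add atoms: none
Why: Hydride reduction of the ester to the primary alcohol should be clean because the diene is not conjugated to the carbonyl and the basic work-up avoids ionisation at C6.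

Step 4
Reactants: 6 (1R,6R)-1-(hydroxymethyl)cyclohexa-2,4-diene-1,6-diol; 7 benzoyl chloride
Product: 8 [(1R,6R)-1,6-dihydroxycyclohexa-2,4-dien-1-yl]methyl benzoate (cis diol)
Conditions: BzCl (1.05 equiv), 2,4,6-collidine, CH2Cl2, −40 to −10 °C
Reagents that add atoms: benzoyl chloride, O=C(Cl)c1ccccc1
Why: Nucleophilic acyl substitution (O-benzoylation) should be fastest at the primary C7 hydroxyl, since the secondary C6 hydroxyl beside the quaternary centre and the tertiary C1 hydroxyl react far more slowly at low temperature with a hindered base.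

Step 5
Reactants: 8 [(1R,6R)-1,6-dihydroxycyclohexa-2,4-dien-1-yl]methyl benzoate
Product: 10 [(1R,6S)-1,6-dihydroxycyclohexa-2,4-dien-1-yl]methyl benzoate (trans diol), via dienone 9 (not isolated)
Conditions: (COCl)2, DMSO, CH2Cl2, −78 °C; Et3N, −78 °C; then MeOH, CeCl3·7H2O, NaBH4, −78 °C; one pot, about 0.02 M
Reagents that add atoms: none
Why: Swern oxidation of the secondary C6 carbinol followed in the same flask by Luche 1,2-reduction should invert C6 without ionisation at C6 (which would pass through an achiral pentadienyl cation and erase C1), with the dienone kept cold and dilute so that reduction outruns its [4+2] self-dimerisation and with hydride entering on the face of the small C1 hydroxyl, which can also bind the borohydride, opposite the C7H2OBz group, so that the new C6 hydroxyl ends up trans to the C1 hydroxyl.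

Step 6
Reactants: 10 [(1R,6S)-1,6-dihydroxycyclohexa-2,4-dien-1-yl]methyl benzoate; 11 tert-butyldimethylsilyl chloride
Product: 12 [(1R,6S)-6-(tert-butyldimethylsilyloxy)-1-hydroxycyclohexa-2,4-dien-1-yl]methyl benzoate (C1–OH and C6–OSi trans)
Conditions: TBSCl, imidazole, DMF, 20 °C
Reagents that add atoms: tert-butyldimethylsilyl chloride, C[Si](C)(Cl)C(C)(C)C
Why: Imidazole-promoted silyl ether formation should occur only at the secondary C6 hydroxyl, leaving the tertiary C1 hydroxyl free and the C7 benzoate in place.

Step 7
Reactants: 12 [(1R,6S)-6-(tert-butyldimethylsilyloxy)-1-hydroxycyclohexa-2,4-dien-1-yl]methyl benzoate; 2 dioxygen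
Product: 13 [(1S,2S,5R,6S)-6-(tert-butyldimethylsilyloxy)-2,5-epidioxy-1-hydroxycyclohex-3-en-1-yl]methyl benzoate (a 2,3-dioxabicyclo[2.2.2]oct-5-ene; peroxide bridge cis to C1–OH and trans to C6–OSi)
Conditions: O2, 5,10,15,20-tetraphenylporphyrin (cat.), visible light, CH2Cl2, −30 °C
Reagents that add atoms: dioxygen, O=O
Why: Sensitised singlet oxygen should add as a two-atom dienophile to the ring-locked s-cis C2=C3–C4=C5 diene in a concerted, suprafacial hetero-[4+2] cycloaddition that forms C2–O and C5–O and moves the alkene to C3=C4. The closest known reaction type is the photooxygenation of cyclohexa-1,3-dienes to 2,3-dioxabicyclo[2.2.2]oct-5-enes. The one new ring, the six-membered 1,2-dioxene that completes the bicycle, closes by cycloaddition with both bonds made together across the diene termini, not by cyclisation of a tethered nucleophile. Both new stereocentres, C2 and C5, are set by the face of attack, which the existing C1 and C6 centres control, so the two C–O bonds are cis to each other and cis to the C1 hydroxyl. The selectivity needed is facial: the face opposite the C1 hydroxyl carries both C7H2OBz and the C6 silyl ether, one of which is pseudoaxial over the diene in either half-chair, whereas the hydroxyl face carries only OH and H, and in a non-protic solvent the hydroxyl can hydrogen-bond to the incoming oxygen. Ene reaction at the single allylic hydrogen (C6–H) is the expected minor competitor and is normally slow for conjugated cyclic dienes.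

Step 8
Reactants: 13 [(1S,2S,5R,6S)-6-(tert-butyldimethylsilyloxy)-2,5-epidioxy-1-hydroxycyclohex-3-en-1-yl]methyl benzoate
Product: 14 [(1S,2S,6R)-6-(tert-butyldimethylsilyloxy)-1,2-dihydroxy-5-oxocyclohex-3-en-1-yl]methyl benzoate (C5 ketone, C3=C4, C2–OH cis to C1–OH)
Conditions: Et3N, CH2Cl2, 0 °C
Reagents that add atoms: none
Why: In this Kornblum–DeLaMare rearrangement the amine should remove the bridgehead C5–H antiperiplanar to the O–O bond, giving the C5 ketone and the C2 alcohol with C2 untouched, and C5–H should be preferred because it is flanked by the tertiary C6 and not the quaternary C1 and because the C1 hydroxyl hydrogen-bonds to the oxygen that departs on C2.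

Step 9
Reactants: 14 [(1S,2S,6R)-6-(tert-butyldimethylsilyloxy)-1,2-dihydroxy-5-oxocyclohex-3-en-1-yl]methyl benzoate
Product: 15 [(1S,2S,5S,6S)-6-(tert-butyldimethylsilyloxy)-1,2,5-trihydroxycyclohex-3-en-1-yl]methyl benzoate (C5–OH cis to C6–OSi, trans to C2–OH)
Conditions: NaBH4, CeCl3·7H2O, MeOH, −78 °C
Reagents that add atoms: none
Why: Luche 1,2-reduction of the enone should deliver hydride to C5 on the ring face that is free of the C6 silyl ether and the C7H2OBz group (both sit on the other face), so the new C5 hydroxyl is cis to the C6 silyl ether and trans to the C2 hydroxyl, as the target requires.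

Step 10
Reactants: 15 [(1S,2S,5S,6S)-6-(tert-butyldimethylsilyloxy)-1,2,5-trihydroxycyclohex-3-en-1-yl]methyl benzoate; 7 benzoyl chloride
Product: 16 [(1S,2S,5S,6S)-2,5-bis(benzoyloxy)-6-(tert-butyldimethylsilyloxy)-1-hydroxycyclohex-3-en-1-yl]methyl benzoate
Conditions: BzCl (2.5 equiv), pyridine, DMAP (cat.), CH2Cl2, 0 to 20 °C
Reagents that add atoms: benzoyl chloride, O=C(Cl)c1ccccc1
Why: DMAP-catalysed acylation should esterify the two secondary allylic hydroxyls at C2 and C5, while the tertiary C1 hydroxyl is too hindered to react and the silyl ether is stable to pyridine.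

Step 11
Reactants: 16 [(1S,2S,5S,6S)-2,5-bis(benzoyloxy)-6-(tert-butyldimethylsilyloxy)-1-hydroxycyclohex-3-en-1-yl]methyl benzoate
Product: 17 [(1R,2S,5S,6S)-2,5-bis(benzoyloxy)-1,6-dihydroxycyclohex-3-en-1-yl]methyl benzoate (target)
Conditions: HF·pyridine, pyridine, THF, 0 to 20 °C
Reagents that add atoms: none
Why: Fluoride-driven Si–O cleavage under buffered, non-basic conditions should free the C6 hydroxyl without forming an alkoxide that could pull a benzoate over from C5 or C7, and the allylic benzoates are stable to HF·pyridine.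

Compound list
1 | sodium benzoate | [Na+].[O-]C(=O)c1ccccc1 | starting material
2 | dioxygen | O=O | starting material
3 | (1S,6R)-1,6-dihydroxycyclohexa-2,4-diene-1-carboxylic acid (cis diol) | OC(=O)[C@]1(O)C=CC=C[C@H]1O | intermediate
4 | iodomethane | CI | starting material
5 | methyl (1S,6R)-1,6-dihydroxycyclohexa-2,4-diene-1-carboxylate | COC(=O)[C@]1(O)C=CC=C[C@H]1O | intermediate
6 | (1R,6R)-1-(hydroxymethyl)cyclohexa-2,4-diene-1,6-diol | OC[C@]1(O)C=CC=C[C@H]1O | intermediate
7 | benzoyl chloride | O=C(Cl)c1ccccc1 | starting material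
8 | [(1R,6R)-1,6-dihydroxycyclohexa-2,4-dien-1-yl]methyl benzoate (cis diol) | O=C(OC[C@]1(O)C=CC=C[C@H]1O)c1ccccc1 | intermediate
9 | [(1R)-1-hydroxy-6-oxocyclohexa-2,4-dien-1-yl]methyl benzoate (dienone) | O=C(OC[C@]1(O)C=CC=CC1=O)c1ccccc1 | intermediate (not isolated)
10 | [(1R,6S)-1,6-dihydroxycyclohexa-2,4-dien-1-yl]methyl benzoate (trans diol) | O=C(OC[C@]1(O)C=CC=C[C@@H]1O)c1ccccc1 | intermediate
11 | tert-butyldimethylsilyl chloride | C[Si](C)(Cl)C(C)(C)C | starting material
12 | [(1R,6S)-6-(tert-butyldimethylsilyloxy)-1-hydroxycyclohexa-2,4-dien-1-yl]methyl benzoate | O=C(OC[C@]1(O)C=CC=C[C@@H]1O[Si](C)(C)C(C)(C)C)c1ccccc1 | intermediate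
13 | [(1S,2S,5R,6S)-6-(tert-butyldimethylsilyloxy)-2,5-epidioxy-1-hydroxycyclohex-3-en-1-yl]methyl benzoate (endoperoxide) | O=C(OC[C@]1(O)[C@@H]2C=C[C@@H](OO2)[C@@H]1O[Si](C)(C)C(C)(C)C)c1ccccc1 | intermediate
14 | [(1S,2S,6R)-6-(tert-butyldimethylsilyloxy)-1,2-dihydroxy-5-oxocyclohex-3-en-1-yl]methyl benzoate | O=C(OC[C@]1(O)[C@@H](O)C=CC(=O)[C@@H]1O[Si](C)(C)C(C)(C)C)c1ccccc1 | intermediate
15 | [(1S,2S,5S,6S)-6-(tert-butyldimethylsilyloxy)-1,2,5-trihydroxycyclohex-3-en-1-yl]methyl benzoate | O=C(OC[C@]1(O)[C@@H](O)C=C[C@H](O)[C@@H]1O[Si](C)(C)C(C)(C)C)c1ccccc1 | intermediate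
16 | [(1S,2S,5S,6S)-2,5-bis(benzoyloxy)-6-(tert-butyldimethylsilyloxy)-1-hydroxycyclohex-3-en-1-yl]methyl benzoate | O=C(OC[C@]1(O)[C@@H](OC(=O)c2ccccc2)C=C[C@H](OC(=O)c2ccccc2)[C@@H]1O[Si](C)(C)C(C)(C)C)c1ccccc1 | intermediate
17 | [(1R,2S,5S,6S)-2,5-bis(benzoyloxy)-1,6-dihydroxycyclohex-3-en-1-yl]methyl benzoate | O=C(OC[C@]1(O)[C@@H](OC(=O)c2ccccc2)C=C[C@H](OC(=O)c2ccccc2)[C@@H]1O)c1ccccc1 | target

Total step count: 11. Longest linear sequence: 11 steps (1 to 17).

Steps most likely to fail

1. Step 5 (C6 inversion). The transient dienone may undergo [4+2] self-dimerisation faster than it is reduced, or hydride may be delivered on the C7 face and simply regenerate the cis diol. The fallback sets out from 8 and comes back at 10. Mitsunobu displacement at C6 with chloroacetic acid (PPh3, DIAD, toluene, 0 °C) should give, by SN2 inversion and without any ketone, the C6-inverted chloroacetate [(1R,6S)-6-(chloroacetoxy)-1-hydroxycyclohexa-2,4-dien-1-yl]methyl benzoate F1. Thiourea with NaHCO3 in ethanol then removes the chloroacetyl group selectively beside the C7 benzoate and delivers 10.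

2. Step 7 (key cycloaddition). Facial discrimination may be insufficient, with oxygen adding on the C7 face, or ene reaction at C6–H may compete. The fallback sets out from 12 and comes back at 15, bypassing steps 8 and 9. Epoxidation with t-BuOOH and catalytic VO(acac)2, directed by the allylic C1 hydroxyl through a vanadium alkoxide, should place an epoxide across C2–C3 on the hydroxyl face, giving the vinyl epoxide F2. Sodium benzeneselenolate ((PhSe)2, NaBH4, EtOH) should open it at the allylic carbon C3 with inversion to give the trans hydroxy selenide F3. Oxidation (H2O2, pyridine, THF, 0 °C) then triggers the suprafacial [2,3]-sigmatropic shift of the allylic selenoxide, which moves oxygen to C5 on the face that carried selenium and the alkene to C3=C4, giving 15.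

3. Step 8 (peroxide opening). The base may abstract C2–H in place of C5–H and give the wrong ketone, or it may epimerise C6 next to the new carbonyl. The fallback sets out from 13 and comes back at 16. Reduction of the O–O bond with Zn in AcOH/CH2Cl2 at 0 °C should give the cis ene-diol F4, with the C2 and C5 hydroxyls both on the face of the C1 hydroxyl. Mitsunobu esterification with benzoic acid (PPh3, DIAD, THF, 0 °C) should act only at C5, because C2 is neopentyl-like beside the quaternary C1, and give the C5-inverted monobenzoate F5. Benzoylation of the remaining C2 hydroxyl (BzCl, pyridine, DMAP) then gives 16.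

Further compounds
F1 | step 5 | [(1R,6S)-6-(chloroacetoxy)-1-hydroxycyclohexa-2,4-dien-1-yl]methyl benzoate | O=C(OC[C@]1(O)C=CC=C[C@@H]1OC(=O)CCl)c1ccccc1
F2 | step 7 | [6-(tert-butyldimethylsilyloxy)-2,3-epoxy-1-hydroxycyclohex-4-en-1-yl]methyl benzoate, epoxide cis to C1–OH, C6–OSi trans to C1–OH | O=C(OC[C@]1(O)[C@H]2O[C@H]2C=C[C@@H]1O[Si](C)(C)C(C)(C)C)c1ccccc1
F3 | step 7 | [6-(tert-butyldimethylsilyloxy)-1,2-dihydroxy-3-(phenylselanyl)cyclohex-4-en-1-yl]methyl benzoate, C2–OH cis to C1–OH, C3–Se trans to C2–OH | O=C(OC[C@]1(O)[C@@H](O)[C@H]([Se]c2ccccc2)C=C[C@@H]1O[Si](C)(C)C(C)(C)C)c1ccccc1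
F4 | step 8 | [6-(tert-butyldimethylsilyloxy)-1,2,5-trihydroxycyclohex-3-en-1-yl]methyl benzoate, C2–OH and C5–OH both cis to C1–OH (C5 epimer of 15) | O=C(OC[C@]1(O)[C@@H](O)C=C[C@@H](O)[C@@H]1O[Si](C)(C)C(C)(C)C)c1ccccc1
F5 | step 8 | [5-(benzoyloxy)-6-(tert-butyldimethylsilyloxy)-1,2-dihydroxycyclohex-3-en-1-yl]methyl benzoate, C5–OBz cis to C6–OSi, C2–OH cis to C1–OH | O=C(OC[C@]1(O)[C@@H](O)C=C[C@H](OC(=O)c2ccccc2)[C@@H]1O[Si](C)(C)C(C)(C)C)c1ccccc1
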